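## Retrosynthetic overview
1. Cut the C(sp3)–C(sp2) bond between the chroman ethyl arm and the side-chain alkene. It is made by hydrozirconation of 2-vinylchroman **10**, then Negishi coupling with E-vinyl iodide **19**.
2. The chroman comes from a Pd-catalysed dynamic kinetic asymmetric allylic etherification (Trost DYKAT) of a formylphenol with isoprene monoxide. This sets the quaternary ArO–C2 stereocentre directly. The ring is then closed by RCM, and the CH2OH carbon is converted to a vinyl group.
3. The side chain is built separately. Wittig gives the E-enal, Brown allylation sets the carbinol, cross-metathesis installs the prenyl group, and Negishi carboalumination/iodination gives the E-vinyl iodide.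
4. Ring order: the dihydropyran ring forms once, by RCM (Step 5), before the fragments are joined. Both stereocentres are set before coupling, and one global desilylation finishes the synthesis.

Assumptions:
- Mono-silylation of methylhydroquinone occurs at the less hindered 4-OH, and the regioisomers are separable.
- The (R,R)-Trost ligand gives the (S)-ether **5**; if it does not, use the (S,S) ligand.
- (+)-Ipc2B(allyl) delivers allyl to the Re face of enal **14**, giving the (R)-carbinol **15**. Mosher analysis will confirm this; otherwise use (−)-Ipc2B(allyl).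
- CIP labels change between intermediates and target without any change in spatial arrangement. C2 is (S) in **5–10**, where the vinyl or CH2OH/CHO group outranks ring C3, and (R) in the target, where the chain CH2 ranks below ring C3.

## Route

**Step 1**
Reactants: **1** 2-methylhydroquinone
Product: **2** 2-methyl-4-(triisopropylsilyloxy)phenol
Conditions: TIPSCl (1.0 equiv), imidazole, DMF, 0 °C → rt
Reagents that add atoms: TIPSCl, CC(C)[Si](Cl)(C(C)C)C(C)C
Why: Silylation with a bulky silyl chloride occurs at the OH remote from the methyl group, leaving the hindered phenol free. No stereocentre is involved.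

**Step 2**
Reactants: **2**
Product: **3** 2-hydroxy-3-methyl-5-(TIPSO)benzaldehyde
Conditions: (CH2O)n, MgCl2, Et3N, MeCN, reflux
Reagents that add atoms: paraformaldehyde, C=O
Why: Casnati–Skattebøl ortho-formylation through the magnesium phenoxide; only one ortho position is free. The formyl carbon becomes C4 of the chroman, and the ring carbon that carries it becomes C4a.

**Step 3**
Reactants: **3**; **4** 2-methyl-2-vinyloxirane (racemic)
Product: **5** (S)-2-[2-formyl-6-methyl-4-(TIPSO)phenoxy]-2-methylbut-3-en-1-ol
Conditions: Pd2(dba)3·CHCl3 (2.5 mol%), (R,R)-DACH-naphthyl Trost ligand (7.5 mol%), CH2Cl2, rt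
Reagents that add atoms: none
Why: Pd-catalysed asymmetric allylic alkylation (DYKAT). The racemic vinyl epoxide ionises to a π-allyl Pd alkoxide that equilibrates. The chiral ligand directs attack of the phenoxide at the more substituted terminus, forming the tertiary aryl ether stereocentre (S) and releasing the CH2OH. This is precedented by the addition of hindered ortho-substituted phenols (a bromotrimethylhydroquinone) to isoprene monoxide in vitamin E chroman syntheses, and is extended here to a formylphenol.

**Step 4**
Reactants: **5**
Product: **6** (S)-2-[2-ethenyl-6-methyl-4-(TIPSO)phenoxy]-2-methylbut-3-en-1-ol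
Conditions: Ph3PCH3Br (3 equiv), KOtBu (3 equiv), THF, 0 °C → rt
Reagents that add atoms: methylenetriphenylphosphorane (CH2 donor), C=[P](c1ccccc1)(c1ccccc1)c1ccccc1
Why: Wittig methylenation converts the aryl aldehyde to a styrene. The free CH2OH only consumes one extra equivalent of ylide, and the quaternary stereocentre is untouched.

**Step 5**
Reactants: **6**
Product: **7** (S)-[2,8-dimethyl-6-(TIPSO)-2H-chromen-2-yl]methanol
Conditions: Grubbs II (5 mol%), CH2Cl2 (0.01 M), 40 °C
Reagents that add atoms: none (ethylene is lost)
Why: Ring-closing metathesis of the styrene with the vinyl group on the quaternary carbon forms the six-membered 2H-chromene (RCM). The C2 configuration is retained, and RCM avoids the 5-exo/6-endo problem of a Heck closure.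

**Step 6**
Reactants: **7**
Product: **8** (S)-[2,8-dimethyl-6-(TIPSO)chroman-2-yl]methanol
Conditions: H2 (1 atm), 10% Pd/C, EtOAc, rt
Reagents that add atoms: none (H2 only)
Why: Heterogeneous hydrogenation of the cis ring alkene, which is the only alkene present. The TIPS ether and the tertiary aryl ether are inert.

**Step 7**
Reactants: **8**
Product: **9** (S)-2,8-dimethyl-6-(TIPSO)chromane-2-carbaldehyde
Conditions: Dess–Martin periodinane, NaHCO3, CH2Cl2, 0 °C → rt
Reagents that add atoms: none
Why: Mild oxidation of the neopentyl alcohol. The aldehyde has no α-hydrogen, so C2 cannot epimerise.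

**Step 8**
Reactants: **9**
Product: **10** (S)-2-ethenyl-2,8-dimethyl-6-(TIPSO)chromane
Conditions: Ph3PCH3Br, KOtBu, THF, 0 °C → rt
Reagents that add atoms: methylenetriphenylphosphorane (CH2 donor), C=[P](c1ccccc1)(c1ccccc1)c1ccccc1
Why: Wittig methylenation installs the terminal alkene that becomes C1'–C2' of the chain. C2 is unchanged.

**Step 9**
Reactants: **11** 5-(trimethylsilyl)pent-4-yn-1-ol
Product: **12** 5-(trimethylsilyl)pent-4-ynal
Conditions: DMP, CH2Cl2, rt (crude aldehyde used immediately)
Reagents that add atoms: none
Why: Mild oxidation that leaves the TMS-alkyne intact.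

**Step 10**
Reactants: **12**; **13** 2-(triphenylphosphoranylidene)propanal
Product: **14** (E)-2-methyl-7-(TMS)hept-2-en-6-ynal
Conditions: **13** (1.2 equiv), CH2Cl2, 40 °C
Reagents that add atoms: none (the ylide is the numbered reactant **13**)
Why: Wittig olefination with a stabilised ylide gives the E-α-methyl enal (>95:5), setting the geometry of the future C7'=C8' alkene.

**Step 11**
Reactants: **14**
Product: **15** (4R,5E)-5-methyl-10-(TMS)deca-1,5-dien-9-yn-4-ol
Conditions: (+)-Ipc2B(allyl), Et2O, −78 °C; then NaBO3·4H2O, THF/H2O, rt
Reagents that add atoms: (+)-allyldiisopinocampheylborane (the allyl group is transferred to the carbonyl carbon), C=CCB(C1CC2CC(C1C)C2(C)C)C1CC2CC(C1C)C2(C)C (pinane stereochemistry not drawn). The perborate work-up only cleaves the O–B bond and oxidises the leftover B–C bonds to isopinocampheol. No atom of it remains in the product, because the carbinol oxygen is the original aldehyde oxygen.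
Why: Brown asymmetric allylboration goes through a Zimmerman–Traxler chair transition state. The reagent delivers allyl to the Re face of the enal and sets the carbinol (R) under reagent control. Mildly basic perborate is used instead of NaOH/H2O2 to spare the alkynyl TMS group.

**Step 12**
Reactants: **15**
Product: **16** TBS ether of **15**
Conditions: TBSOTf, 2,6-lutidine, CH2Cl2, −78 °C
Reagents that add atoms: TBSOTf, C[Si](C)(C(C)(C)C)OS(=O)(=O)C(F)(F)F
Why: Silylation protects the hindered allylic alcohol so it survives the organometallic steps. The TBS group is removed together with TIPS in Step 17.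

**Step 13**
Reactants: **16**
Product: **17** (5R,6E)-2,6-dimethyl-11-(TMS)undeca-2,6-dien-10-yn-5-yl TBS ether
Conditions: Hoveyda–Grubbs II (5 mol%), 2-methyl-2-butene (20 equiv), CH2Cl2, 40 °C
Reagents that add atoms: 2-methyl-2-butene, CC=C(C)C
Why: Cross-metathesis with 2-methyl-2-butene converts the terminal allyl group to the prenyl trisubstituted alkene (Me2C=CH–). The hindered trisubstituted enyl alkene and the TMS-alkyne are expected to be metathesis-silent, but this is a risky step on an advanced polyene.

**Step 14**
Reactants: **17**
Product: **18** (5R,6E)-2,6-dimethylundeca-2,6-dien-10-yn-5-yl TBS ether (terminal alkyne)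
Conditions: K2CO3, MeOH, rt
Reagents that add atoms: none
Why: Base-mediated C–Si cleavage of the alkynyl TMS; the alkyl TBS ether is stable.

**Step 15**
Reactants: **18**
Product: **19** (5R,6E,10E)-11-iodo-2,6,10-trimethylundeca-2,6,10-trien-5-yl TBS ether
Conditions: AlMe3, Cp2ZrCl2 (cat.), ClCH2CH2Cl, 0 °C → rt; then I2, THF, −30 °C
Reagents that add atoms: trimethylaluminium, C[Al](C)C; iodine, II
Why: Negishi Zr-catalysed carboalumination adds Me–Al syn across the terminal alkyne, with Me on the internal carbon and Al on the terminal carbon. Iodinolysis with retention gives the E-trisubstituted vinyl iodide (Me cis to I, chain trans to I), as the target requires. The trisubstituted alkenes and the silyl ether are inert.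

**Step 16**
Reactants: **10**; **19**
Product: **20** bis-silylated Sargachromanol C (TIPS on the phenol, TBS on the carbinol)
Conditions: **10** + Cp2Zr(H)Cl (1.0 equiv), CH2Cl2, rt; then ZnCl2, **19** (0.9 equiv), Pd(PPh3)4 (5 mol%), THF, 50 °C
Reagents that add atoms: none (the Zr–H adds only hydrogen)
Why: Proposed new method: Schwartz hydrozirconation is anti-Markovnikov and should give a primary alkyl-Zr(IV) at the terminal CH2 of the vinyl group, even next to the quaternary centre. Zr→Zn transmetalation, oxidative addition of Pd(0) into the vinyl iodide, transmetalation and reductive elimination then join the fragments with retention of alkene geometry. The closest known reaction is Negishi alkyl–alkenyl coupling of alkylzirconocene chlorides. The neopentyl-adjacent Zr and the allylic silyl ether are the untested features. Using 1.0 equiv of hydride and adding **19** afterwards prevents hydrozirconation of the side-chain alkenes.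

**Step 17**
Reactants: **20**
Product: **21** Sargachromanol C
Conditions: TBAF (3 equiv), THF, 0 °C → rt, under Ar; NH4Cl quench
Reagents that add atoms: none
Why: Fluoride cleaves both the aryl TIPS and the alkyl TBS ether in one step. No stereocentre is affected, and the inert atmosphere limits oxidation of the electron-rich chroman-6-ol.

## Compound list
1 | 2-methylbenzene-1,4-diol | Cc1cc(O)ccc1O | starting material
2 | 2-methyl-4-(TIPSO)phenol | Cc1cc(O[Si](C(C)C)(C(C)C)C(C)C)ccc1O | intermediate
3 | 2-hydroxy-3-methyl-5-(TIPSO)benzaldehyde | Cc1cc(O[Si](C(C)C)(C(C)C)C(C)C)cc(C=O)c1O | intermediate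
4 | 2-methyl-2-vinyloxirane (racemic) | C=CC1(C)CO1 | starting material
5 | (S)-2-[2-formyl-6-methyl-4-(TIPSO)phenoxy]-2-methylbut-3-en-1-ol | OC[C@](Oc1c(C=O)cc(O[Si](C(C)C)(C(C)C)C(C)C)cc1C)(C)C=C | intermediate
6 | (S)-2-[2-ethenyl-6-methyl-4-(TIPSO)phenoxy]-2-methylbut-3-en-1-ol | OC[C@](Oc1c(C=C)cc(O[Si](C(C)C)(C(C)C)C(C)C)cc1C)(C)C=C | intermediate
7 | (S)-[2,8-dimethyl-6-(TIPSO)-2H-chromen-2-yl]methanol | OC[C@]1(C)C=Cc2cc(O[Si](C(C)C)(C(C)C)C(C)C)cc(C)c2O1 | intermediate
8 | (S)-[2,8-dimethyl-6-(TIPSO)chroman-2-yl]methanol | OC[C@]1(C)CCc2cc(O[Si](C(C)C)(C(C)C)C(C)C)cc(C)c2O1 | intermediate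
9 | (S)-2,8-dimethyl-6-(TIPSO)chromane-2-carbaldehyde | O=C[C@]1(C)CCc2cc(O[Si](C(C)C)(C(C)C)C(C)C)cc(C)c2O1 | intermediate
10 | (S)-2-ethenyl-2,8-dimethyl-6-(TIPSO)chromane | C=C[C@]1(C)CCc2cc(O[Si](C(C)C)(C(C)C)C(C)C)cc(C)c2O1 | intermediate
11 | 5-(trimethylsilyl)pent-4-yn-1-ol | C[Si](C)(C)C#CCCCO | starting material
12 | 5-(trimethylsilyl)pent-4-ynal | C[Si](C)(C)C#CCCC=O | intermediate
13 | 2-(triphenylphosphoranylidene)propanal | CC(C=O)=[P](c1ccccc1)(c1ccccc1)c1ccccc1 | starting material
14 | (E)-2-methyl-7-(TMS)hept-2-en-6-ynal | O=C/C(C)=C/CCC#C[Si](C)(C)C | intermediate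
15 | (4R,5E)-5-methyl-10-(TMS)deca-1,5-dien-9-yn-4-ol | C=CC[C@@H](O)/C(C)=C/CCC#C[Si](C)(C)C | intermediate
16 | TBS ether of 15 | C=CC[C@@H](O[Si](C)(C)C(C)(C)C)/C(C)=C/CCC#C[Si](C)(C)C | intermediate
17 | (5R,6E)-2,6-dimethyl-11-(TMS)undeca-2,6-dien-10-yn-5-yl TBS ether | CC(C)=CC[C@@H](O[Si](C)(C)C(C)(C)C)/C(C)=C/CCC#C[Si](C)(C)C | intermediate
18 | (5R,6E)-2,6-dimethylundeca-2,6-dien-10-yn-5-yl TBS ether | CC(C)=CC[C@@H](O[Si](C)(C)C(C)(C)C)/C(C)=C/CCC#C | intermediate
19 | (5R,6E,10E)-11-iodo-2,6,10-trimethylundeca-2,6,10-trien-5-yl TBS ether | CC(C)=CC[C@@H](O[Si](C)(C)C(C)(C)C)/C(C)=C/CC/C(C)=C/I | intermediate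
20 | bis-silylated Sargachromanol C | CC(C)=CC[C@@H](O[Si](C)(C)C(C)(C)C)/C(C)=C/CC/C(C)=C/CC[C@]1(C)CCc2cc(O[Si](C(C)C)(C(C)C)C(C)C)cc(C)c2O1 | intermediate
21 | Sargachromanol C, (2R)-2-[(3E,7E,9R)-9-hydroxy-4,8,12-trimethyltrideca-3,7,11-trien-1-yl]-2,8-dimethylchroman-6-ol | CC(C)=CC[C@@H](O)/C(C)=C/CC/C(C)=C/CC[C@]1(C)CCc2cc(O)cc(C)c2O1 | target

## Totals
- Total steps: 17.
- Longest linear sequence: 10 steps (1→2→3→4→5→6→7→8→16→17). The side-chain branch is 9 steps (9→10→11→12→13→14→15→16→17).

## Three steps most likely to fail
1. **Step 3 (Pd-DYKAT with a hindered o-formylphenol).** Attack at a tertiary π-allyl terminus by a 2,6-disubstituted, electron-poor phenoxide may be slow or give low ee.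
   Fallback: make racemic **5** with an achiral Pd/phosphine catalyst, carry it through to alcohol **8**, and resolve there by lipase acylation (vinyl acetate, Amano PS) or preparative chiral HPLC.
2. **Step 13 (prenylation by cross-metathesis on an advanced polyene).** Metathesis at the hindered trisubstituted alkene could scramble the chain.
   Fallback: build the carbinol by ketone reduction instead. Do a Masamune–Roush HWE of aldehyde **12** with (EtO)2P(O)CH(Me)C(O)CH2CH=CMe2 to give the E-enone, then (S)-CBS reduction at −78 °C. This removes the allylation and metathesis steps, but the β,γ-unsaturated ketone must be kept from isomerising into conjugation.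
3. **Step 16 (hydrozirconation/Negishi coupling).** The hindered alkylzirconium may fail to transmetalate, or the allylic silyl ether may interfere.
   Fallback: hydroborate **10** with 9-BBN and couple the alkyl-9-BBN with **19** under B-alkyl Suzuki conditions (Pd(dppf)Cl2, AsPh3, Cs2CO3, aqueous THF/DMF).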